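**Assumption:** the target has no stereocentre and no stereogenic double bond, so it is achiral and needs no stereocontrol; the side chain is read as unbranched henicosyl (C21).

## Retrosynthetic overview

1. All atoms come from 2-picoline (1) and 1-bromoicosane (2): picolyl anion 3 plus 2 gives 2-henicosylpyridine (4), the only C–C bond made, and N-oxidation gives 5.
2. Key disconnection: the pyrrole N1–C2 bond and the formyl C=O are traced back to N-oxide 5. The oxygen moves to C6 (oxaziridine 6, 1,2-oxazepine 7), nitrogen closes onto C5 (2H-pyrrole 8), and tautomerisation gives target 9.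
3. Ring order: the pyridine ring is bought. The pyrrole is the only ring formed, last, by contraction of the pyridine; C6 of the pyridine becomes the CHO carbon.

## Route

Step 1
Reactants: 1 2-methylpyridine (2-picoline); 2 1-bromoicosane
Product: 4 2-henicosylpyridine, via 2-picolyllithium 3 (not isolated)
Conditions: 1 (1.3 equiv), n-BuLi (1.25 equiv), THF, −78 → −20 °C, 45 min; then 2 (1.0 equiv) in THF, −20 °C → rt, 4 h
Reagents that add atoms: none
Why: The 2-methyl group is deprotonated by n-BuLi to the aza-allyl anion 3, which alkylates the primary bromide by SN2 (lateral lithiation–alkylation); the excess of 1 suppresses dialkylation and no stereocentre is formed.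

Step 2
Reactants: 4 2-henicosylpyridine
Product: 5 2-henicosylpyridine 1-oxide
Conditions: mCPBA (1.2 equiv), CH2Cl2, 0 °C → rt, 3 h; filtration through basic alumina
Reagents that add atoms: mCPBA (3-chloroperoxybenzoic acid), OOC(=O)c1cccc(Cl)c1
Why: The pyridine nitrogen is the only oxidisable site, so peracid N-oxidation (electrophilic oxygen transfer) is clean and the saturated chain is inert.

Step 3
Reactants: 5 2-henicosylpyridine 1-oxide
Product: 9 5-henicosyl-1H-pyrrole-2-carbaldehyde (target), via oxaziridine 6 (not isolated), via 1,2-oxazepine 7 (not isolated), via 2H-pyrrole 8 (not isolated)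
Conditions: hν 254 nm (low-pressure Hg, FEP-coil flow reactor, ca. 10 min residence, run to ca. 80% conversion), Cu(OTf)2 (5 equiv), t-BuOH/H2O 9:1 (5 mM), 35 °C, Ar; aq. Na2EDTA/NaHCO3 work-up, chromatography
Reagents that add atoms: none
Why: Proposed new method: a copper(II)-templated, α′-selective photochemical oxygen-walk ring contraction of a 2-alkylpyridine N-oxide in a single largely organic phase. ππ* excitation of 5 should move the N-oxide oxygen onto the unsubstituted C6, because this keeps the henicosyl group on an sp2 C=N carbon and avoids a fully substituted oxaziridine carbon, giving 6. Electrocyclic opening then gives 7 (new C6–O bond), and Cu(II)-assisted N–O cleavage with a 1,3-shift of nitrogen to C5 makes the new C–N bond of 8, which tautomerises to aromatic 9. The closest known reaction type is the photochemical ring contraction of simple pyridine N-oxides to 2-formylpyrroles in aqueous copper(II) salt solution; it has not been shown with regiocontrol on a 2-(long-chain alkyl) N-oxide or outside water.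

## Compound list

1 | 2-methylpyridine (2-picoline) | Cc1ccccn1 | starting material
2 | 1-bromoicosane | CCCCCCCCCCCCCCCCCCCCBr | starting material
3 | (pyridin-2-ylmethyl)lithium (2-picolyllithium) | [Li]Cc1ccccn1 | intermediate
4 | 2-henicosylpyridine | CCCCCCCCCCCCCCCCCCCCCc1ccccn1 | intermediate
5 | 2-henicosylpyridine 1-oxide | CCCCCCCCCCCCCCCCCCCCCc1cccc[n+]1[O-] | intermediate
6 | 2-henicosyl-7-oxa-1-azabicyclo[4.1.0]hepta-2,4-diene (oxaziridine, racemic, transient) | CCCCCCCCCCCCCCCCCCCCCC1=CC=CC2ON12 | intermediate
7 | 3-henicosyl-1,2-oxazepine | CCCCCCCCCCCCCCCCCCCCCC1=NOC=CC=C1 | intermediate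
8 | 5-henicosyl-2H-pyrrole-2-carbaldehyde (racemic, transient) | CCCCCCCCCCCCCCCCCCCCCC1=NC(C=O)C=C1 | intermediate
9 | 5-henicosyl-1H-pyrrole-2-carbaldehyde | CCCCCCCCCCCCCCCCCCCCCc1ccc(C=O)[nH]1 | target

## Step count

Total step count: 3. Longest linear sequence: 3 steps (1 or 2 → 4 → 5 → 9).

## Steps most likely to fail, with fallbacks

**Step 3 (proposed ring contraction), the main risk.** The oxygen may instead move to C2 and give the isomeric 2-acylpyrrole. Deoxygenation back to 4 (recyclable through step 2), hydroxypyridines from a further oxygen walk, and secondary photolysis of 9 can all lower the yield. A yield of roughly 30–45% is a realistic expectation by analogy with the aqueous parent reaction. The fallback uses only known chemistry; it sets out from 2 and comes back to the route at 9. Bromide 2 is converted with Mg in THF into icosylmagnesium bromide F1. F1 (2.3 equiv, one equivalent is consumed by the N–H) is added to commercial 1H-pyrrole-2-carbaldehyde at 0 °C → rt and quenched with aq. NH4Cl to give 1-(1H-pyrrol-2-yl)henicosan-1-ol F2. Crude F2 is deoxygenated with NaBH4 in refluxing i-PrOH (through the azafulvene) to 2-henicosyl-1H-pyrrole F3. Vilsmeier–Haack formylation (POCl3, DMF, 0 °C → rt; aq. NaOAc) at the free α-position then gives 9.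

**Step 1 (lateral alkylation).** The waxy bromide is poorly soluble at low temperature, and some dialkylation at the new α-CH2 or elimination of 2 may occur. The fallback replaces alkylation by olefination and hydrogenation; it sets out from 2 and comes back at 4. Bromide 2 and PPh3 (MeCN, reflux) give icosyl(triphenyl)phosphonium bromide F4. NaHMDS in THF gives the ylide icosylidene(triphenyl)phosphorane F5, which reacts with commercial pyridine-2-carbaldehyde (−78 °C → rt) to give 2-[(Z)-henicos-1-en-1-yl]pyridine F6; any E isomer is equally usable. Hydrogenation (H2, 1 atm, Pd/C, EtOAc) gives 4.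

**Step 2 (N-oxidation).** The chemistry is safe, but the amphiphilic N-oxide can hold on to 3-chlorobenzoic acid and give emulsions or losses on purification. The fallback inverts the order of oxidation and C–C bond formation; it sets out from 1 and comes back at 5. Picoline 1 is oxidised first (mCPBA, or H2O2/AcOH, with distillation) to 2-methylpyridine 1-oxide F7. Lateral lithiation with LDA in THF at −78 °C gives [(1-oxidopyridin-1-ium-2-yl)methyl]lithium F8, which is alkylated with 2 (−78 °C → rt) to give 5 directly.

## Further compounds

F1 | step 3 | icosylmagnesium bromide | CCCCCCCCCCCCCCCCCCCC[Mg]Br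
F2 | step 3 | 1-(1H-pyrrol-2-yl)henicosan-1-ol (racemic) | CCCCCCCCCCCCCCCCCCCCC(O)c1ccc[nH]1
F3 | step 3 | 2-henicosyl-1H-pyrrole | CCCCCCCCCCCCCCCCCCCCCc1ccc[nH]1
F4 | step 1 | icosyl(triphenyl)phosphonium bromide | CCCCCCCCCCCCCCCCCCCC[P+](c1ccccc1)(c1ccccc1)c1ccccc1.[Br-]
F5 | step 1 | icosylidene(triphenyl)phosphorane | CCCCCCCCCCCCCCCCCCCC=P(c1ccccc1)(c1ccccc1)c1ccccc1
F6 | step 1 | 2-[(Z)-henicos-1-en-1-yl]pyridine | CCCCCCCCCCCCCCCCCCC/C=C\c1ccccn1
F7 | step 2 | 2-methylpyridine 1-oxide | Cc1cccc[n+]1[O-]
F8 | step 2 | [(1-oxidopyridin-1-ium-2-yl)methyl]lithium | [Li]Cc1cccc[n+]1[O-]
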